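**Retrosynthetic overview** (TBSO = tert-butyldimethylsilyloxy)

1. Locants: C1 lactone carbonyl, O2, C3, C4, benzene carbons C4a, C5–C8, C8a (ring A), lactone ring (ring B), side chain C1'–C11'. The target is opened at the C6–O methyl bond and the O2–C1 lactone bond to a methyl 2-alkyl-4,6-dihydroxybenzoate with silyl ethers on the C3 and C6' oxygens.
2. The strategy rests on ring A: oxygen on C6 and C8 and carbon branches on C8a (C1) and C4a (C4) alternate as in a folded C1-to-C3 poly-β-carbonyl chain. Ring A is therefore cut at C4a–C8a to a methyl 3,5,7-triketo ester, released from a diketo-dioxinone by loss of acetone and capture of the acylketene by methanol.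
3. The diketo-dioxinone is cut at C4a–C5: dianion of 2,2-dimethyl-6-(2-oxopropyl)-4H-1,3-dioxin-4-one plus the Weinreb amide of (3R,9S)-3,9-bis(TBSO)tetradecanoic acid.
4. The amide comes from twofold-symmetric dimethyl (3R,9R)-3,9-dihydroxyundecanedioate (an axis through C3' relates C3 and C6'), with one ester end grown into the C7'–C11' pentyl group. The diol comes from a double Noyori hydrogenation of the bis-β-keto ester made from heptanedioyl dichloride, Meldrum's acid and methanol.
5. Ring order: ring A first (step 10), then ring B by lactonisation (step 11).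

Key step: step 10

**Route**

Step 1
Reactants: 1 heptanedioyl dichloride; 2 2,2-dimethyl-1,3-dioxane-4,6-dione (Meldrum's acid); 3 methanol
Product: 5 dimethyl 3,9-dioxoundecanedioate, via bis(acyl) Meldrum's acid adduct 4 (not isolated)
Conditions: 2 (2.1 equiv), pyridine, CH2Cl2, 0 °C to rt; then MeOH, reflux
Reagents that add atoms: none
Why: Oikawa–Yonemitsu C-acylation of Meldrum's acid at both acid chloride ends, followed by methanolysis with loss of acetone and CO2, should give the symmetric bis-β-keto ester in one operation.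

Step 2
Reactants: 5 dimethyl 3,9-dioxoundecanedioate
Product: 6 dimethyl (3R,9R)-3,9-dihydroxyundecanedioate
Conditions: H2 (10 bar), RuCl2[(R)-BINAP] (1 mol %), MeOH, 60 °C
Reagents that add atoms: none
Why: Noyori asymmetric hydrogenation, in which each β-keto ester chelates divalent ruthenium through its ketone and ester oxygens and (R)-BINAP directs hydride to the face that gives the (R)-carbinol, as with methyl acetoacetate; the two remote sites react independently, so both centres are set by the catalyst.

Step 3
Reactants: 6 dimethyl (3R,9R)-3,9-dihydroxyundecanedioate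
Product: 7 dimethyl (3R,9R)-3,9-bis(TBSO)undecanedioate
Conditions: TBSCl, imidazole, DMF, rt
Reagents that add atoms: tert-butyldimethylsilyl chloride, CC(C)(C)[Si](C)(C)Cl
Why: Imidazole-promoted silylation of both secondary alcohols; the TBS ethers are chosen to survive hydride, ylide, Grignard, amide-base and carbonate steps and to be removed by acidic methanol at the end.

Step 4
Reactants: 7 dimethyl (3R,9R)-3,9-bis(TBSO)undecanedioate
Product: 8 methyl (3R,9R)-3,9-bis(TBSO)-11-oxoundecanoate
Conditions: i-Bu2AlH (1.0 equiv), CH2Cl2, −78 °C; MeOH, then aq. KNaC4H4O6 (potassium sodium tartrate)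
Reagents that add atoms: none
Why: Partial ester reduction through the aluminium hemiacetal, which is stable at −78 °C; the two esters are homotopic about the twofold axis, so either gives the same mono-aldehyde, expected as the main part of a statistical mixture from which 7 is recovered and recycled (if 8 and 7 co-elute, the mixture is carried into step 5 and separated there).

Step 5
Reactants: 8 methyl (3R,9R)-3,9-bis(TBSO)-11-oxoundecanoate
Product: 9 methyl (3R,9R,11Z)-3,9-bis(TBSO)tetradec-11-enoate
Conditions: n-PrPPh3Br, NaN(SiMe3)2, THF, 0 °C; then 8, −78 °C to 0 °C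
Reagents that add atoms: propyltriphenylphosphonium bromide, CCC[P+](c1ccccc1)(c1ccccc1)c1ccccc1.[Br-]
Why: Wittig olefination with a salt-free non-stabilised ylide, which at low temperature should take the aldehyde much faster than the remote ester and without enolising the β-silyloxy aldehyde; the Z geometry is of no consequence because the alkene is hydrogenated next.

Step 6
Reactants: 9 methyl (3R,9R,11Z)-3,9-bis(TBSO)tetradec-11-enoate
Product: 10 methyl (3R,9S)-3,9-bis(TBSO)tetradecanoate
Conditions: H2 (1 atm), 10% Pd/C, EtOAc, rt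
Reagents that add atoms: none
Why: Heterogeneous catalytic hydrogenation of a disubstituted alkene in a non-protic solvent that leaves the silyl ethers intact; the C9 descriptor changes from R to S only through the change in CIP ranking, since no bond at that carbon is touched.

Step 7
Reactants: 10 methyl (3R,9S)-3,9-bis(TBSO)tetradecanoate
Product: 11 (3R,9S)-3,9-bis(TBSO)-N-methoxy-N-methyltetradecanamide
Conditions: MeNHOMe·HCl, i-PrMgCl, THF, −20 °C to 0 °C
Reagents that add atoms: N,O-dimethylhydroxylamine hydrochloride, CNOC.Cl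
Why: Direct ester-to-Weinreb-amide aminolysis by the chloromagnesium amide formed in the flask; at low temperature it should occur without β-elimination of the C3 silyloxy group.

Step 8
Reactants: 12 2,2,6-trimethyl-4H-1,3-dioxin-4-one
Product: 14 2,2-dimethyl-6-(2-oxopropyl)-4H-1,3-dioxin-4-one, via lithium dienolate 13 (not isolated)
Conditions: 12 (2.0 equiv), LiN(SiMe3)2 (2.0 equiv), THF, −78 °C; then AcCl (1.0 equiv), −78 °C; aq. HCl
Reagents that add atoms: acetyl chloride, CC(=O)Cl
Why: Vinylogous Claisen-type C-acylation of the dioxinone dienolate at its exocyclic γ-carbon; the second equivalent of dienolate deprotonates the more acidic product and returns 12 on work-up.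

Step 9
Reactants: 14 2,2-dimethyl-6-(2-oxopropyl)-4H-1,3-dioxin-4-one; 11 (3R,9S)-3,9-bis(TBSO)-N-methoxy-N-methyltetradecanamide
Product: 16 6-[(6R,12S)-6,12-bis(TBSO)-2,4-dioxoheptadecyl]-2,2-dimethyl-4H-1,3-dioxin-4-one, via dilithium dianion 15 (not isolated)
Conditions: 14 (2.5 equiv), LiN(i-Pr)2 (5 equiv), THF, −78 °C; then 11, −78 to −40 °C; aq. NH4Cl; product used promptly
Reagents that add atoms: none
Why: Crossed Claisen acylation of a 1,3-dicarbonyl dianion, which reacts at its terminal, more basic carbon with the Weinreb amide; the chelated tetrahedral adduct holds until quench, so no second addition occurs and the C4a–C5 bond is formed.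

Step 10
Reactants: 16 6-[(6R,12S)-6,12-bis(TBSO)-2,4-dioxoheptadecyl]-2,2-dimethyl-4H-1,3-dioxin-4-one; 3 methanol
Product: 20 methyl 2-[(2R,8S)-2,8-bis(TBSO)tridecyl]-4,6-dihydroxybenzoate, via acylketene 17 (not isolated), via methyl triketo ester 18 (not isolated), via cyclic aldol adduct 19 (not isolated)
Conditions: PhMe, MeOH (5 equiv), 110 °C, sealed tube; cool to rt, then Cs2CO3 (2 equiv), MeOH, rt; AcOH quench
Reagents that add atoms: none
Why: At 110 °C the dioxinone ring of 16 should lose acetone by a retro-[4+2] reaction to give acylketene 17, which methanol captures at C1 to give the methyl 3,5,7-triketo ester 18. Cs2CO3 then deprotonates C8a, the carbon flanked by the C1 ester and the C8 ketone, and this enolate adds to the C4a ketone to give aldol 19, which loses water by an E1cB path and enolises to the resorcylate, so that the C4a–C8a bond is formed and ring A is closed. The closest known reaction type is the ketene generation, alcohol trapping and base-mediated aldol aromatisation of diketo-dioxinones to resorcylates, the laboratory counterpart of polyketide cyclisation. Ring A closes in a 6-(enolexo)-exo-trig aldol mode. No stereocentre is created, and the silyl-protected C3 and C6' carbinols beyond C4 are spectators. The step needs C8a-to-C4a aldol closure in preference to Claisen attack of C5 on the ester (acylphloroglucinol), O-closure to a pyrone, and β-elimination of the C3 silyloxy group; the higher acidity of C8a, the mild carbonate–methanol medium (in which ester exchange is degenerate) and room temperature should secure this.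

Step 11
Reactants: 20 methyl 2-[(2R,8S)-2,8-bis(TBSO)tridecyl]-4,6-dihydroxybenzoate
Product: 22 (3R)-6,8-dihydroxy-3-[(6S)-6-hydroxyundecyl]-3,4-dihydro-1H-2-benzopyran-1-one, via desilylated triol ester 21 (not isolated)
Conditions: 1 M HCl in MeOH, rt; then evaporate, p-TsOH (cat.), PhMe, 60 °C
Reagents that add atoms: none
Why: Acid-catalysed methanolysis of both silyl ethers, followed by intramolecular transesterification of the freed C3 hydroxyl onto the ortho ester (six-membered lactonisation, driven by removal of methanol), should close ring B with retention at C3 because the C3–O bond is never broken.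

Step 12
Reactants: 22 (3R)-6,8-dihydroxy-3-[(6S)-6-hydroxyundecyl]-3,4-dihydro-1H-2-benzopyran-1-one
Product: 23 (3R)-8-hydroxy-3-[(6S)-6-hydroxyundecyl]-6-methoxy-3,4-dihydro-1H-2-benzopyran-1-one
Conditions: MeI (1.1 equiv), K2CO3, acetone, rt
Reagents that add atoms: iodomethane, CI
Why: Williamson O-methylation selective for the C6 phenol, which is para to the lactone carbonyl, more acidic and free, whereas the C8 phenol is hydrogen-bonded to C1=O and the C6' alcohol is not deprotonated by carbonate.

**Compound list**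

1 | heptanedioyl dichloride | O=C(Cl)CCCCCC(=O)Cl | starting material
2 | 2,2-dimethyl-1,3-dioxane-4,6-dione | CC1(C)OC(=O)CC(=O)O1 | starting material
3 | methanol | CO | starting material
4 | 5,5'-(1,7-dihydroxyheptane-1,7-diylidene)bis(2,2-dimethyl-1,3-dioxane-4,6-dione) | CC1(C)OC(=O)C(=C(O)CCCCCC(O)=C2C(=O)OC(C)(C)OC2=O)C(=O)O1 | intermediate
5 | dimethyl 3,9-dioxoundecanedioate | COC(=O)CC(=O)CCCCCC(=O)CC(=O)OC | intermediate
6 | dimethyl (3R,9R)-3,9-dihydroxyundecanedioate | COC(=O)C[C@H](O)CCCCC[C@@H](O)CC(=O)OC | intermediate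
7 | dimethyl (3R,9R)-3,9-bis(tert-butyldimethylsilyloxy)undecanedioate | COC(=O)C[C@H](O[Si](C)(C)C(C)(C)C)CCCCC[C@@H](O[Si](C)(C)C(C)(C)C)CC(=O)OC | intermediate
8 | methyl (3R,9R)-3,9-bis(tert-butyldimethylsilyloxy)-11-oxoundecanoate | COC(=O)C[C@H](O[Si](C)(C)C(C)(C)C)CCCCC[C@@H](O[Si](C)(C)C(C)(C)C)CC=O | intermediate
9 | methyl (3R,9R,11Z)-3,9-bis(tert-butyldimethylsilyloxy)tetradec-11-enoate | COC(=O)C[C@H](O[Si](C)(C)C(C)(C)C)CCCCC[C@@H](O[Si](C)(C)C(C)(C)C)C/C=C\CC | intermediate
10 | methyl (3R,9S)-3,9-bis(tert-butyldimethylsilyloxy)tetradecanoate | COC(=O)C[C@H](O[Si](C)(C)C(C)(C)C)CCCCC[C@@H](O[Si](C)(C)C(C)(C)C)CCCCC | intermediate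
11 | (3R,9S)-3,9-bis(tert-butyldimethylsilyloxy)-N-methoxy-N-methyltetradecanamide | CON(C)C(=O)C[C@H](O[Si](C)(C)C(C)(C)C)CCCCC[C@@H](O[Si](C)(C)C(C)(C)C)CCCCC | intermediate
12 | 2,2,6-trimethyl-4H-1,3-dioxin-4-one | CC1=CC(=O)OC(C)(C)O1 | starting material
13 | lithium 2,2-dimethyl-6-methylidene-6H-1,3-dioxin-4-olate | [Li+].C=C1C=C([O-])OC(C)(C)O1 | intermediate
14 | 2,2-dimethyl-6-(2-oxopropyl)-4H-1,3-dioxin-4-one | CC(=O)CC1=CC(=O)OC(C)(C)O1 | intermediate
15 | dilithium dianion of 14 (bis-enolate, deprotonated at the ring-side CH2 and at the methyl group) | [Li+].[Li+].C=C([O-])C=C1C=C([O-])OC(C)(C)O1 | intermediate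
16 | 6-[(6R,12S)-6,12-bis(tert-butyldimethylsilyloxy)-2,4-dioxoheptadecyl]-2,2-dimethyl-4H-1,3-dioxin-4-one | CC1(C)OC(=O)C=C(CC(=O)CC(=O)C[C@H](O[Si](C)(C)C(C)(C)C)CCCCC[C@@H](O[Si](C)(C)C(C)(C)C)CCCCC)O1 | intermediate
17 | (9R,15S)-9,15-bis(tert-butyldimethylsilyloxy)icos-1-ene-1,3,5,7-tetrone (acylketene) | O=C=CC(=O)CC(=O)CC(=O)C[C@H](O[Si](C)(C)C(C)(C)C)CCCCC[C@@H](O[Si](C)(C)C(C)(C)C)CCCCC | intermediate
18 | methyl (9R,15S)-9,15-bis(tert-butyldimethylsilyloxy)-3,5,7-trioxoicosanoate | COC(=O)CC(=O)CC(=O)CC(=O)C[C@H](O[Si](C)(C)C(C)(C)C)CCCCC[C@@H](O[Si](C)(C)C(C)(C)C)CCCCC | intermediate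
19 | methyl 2-[(2R,8S)-2,8-bis(tert-butyldimethylsilyloxy)tridecyl]-2-hydroxy-4,6-dioxocyclohexane-1-carboxylate (ring carbons C1 and C2 as a mixture) | COC(=O)C1C(=O)CC(=O)CC1(O)C[C@H](O[Si](C)(C)C(C)(C)C)CCCCC[C@@H](O[Si](C)(C)C(C)(C)C)CCCCC | intermediate
20 | methyl 2-[(2R,8S)-2,8-bis(tert-butyldimethylsilyloxy)tridecyl]-4,6-dihydroxybenzoate | COC(=O)c1c(O)cc(O)cc1C[C@H](O[Si](C)(C)C(C)(C)C)CCCCC[C@@H](O[Si](C)(C)C(C)(C)C)CCCCC | intermediate
21 | methyl 2-[(2R,8S)-2,8-dihydroxytridecyl]-4,6-dihydroxybenzoate | COC(=O)c1c(O)cc(O)cc1C[C@H](O)CCCCC[C@@H](O)CCCCC | intermediate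
22 | (3R)-6,8-dihydroxy-3-[(6S)-6-hydroxyundecyl]-3,4-dihydro-1H-2-benzopyran-1-one | CCCCC[C@H](O)CCCCC[C@@H]1Cc2cc(O)cc(O)c2C(=O)O1 | intermediate
23 | (3R)-8-hydroxy-3-[(6S)-6-hydroxyundecyl]-6-methoxy-3,4-dihydro-1H-2-benzopyran-1-one | CCCCC[C@H](O)CCCCC[C@@H]1Cc2cc(OC)cc(O)c2C(=O)O1 | target

**Step count**

Total: 12 steps. Longest linear sequence: 11 steps (steps 1–7 and 9–12 from heptanedioyl dichloride); step 8 is a one-step branch.

**Steps most likely to fail**

Step 10. The open triketo ester may close through the C6 enol oxygen to a pyrone or through C5 onto the ester instead of through C8a onto C4a. The C3 silyloxy group may be lost by β-elimination from the C4a ketone before ring closure. Dehydration of the aldol adduct may stall, although the acid of step 11 would complete it.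
Fallback: this sets out from 16 and makes ring A on the intact dioxinone, without any ketene or open triketo ester. Et3N in CH2Cl2 at rt should bring about the same C8a-to-C4a aldol and dehydration, giving the acetonide-protected resorcylate 5-[(2R,8S)-2,8-bis(TBSO)tridecyl]-7-hydroxy-2,2-dimethyl-4H-1,3-benzodioxin-4-one F1. Its only free phenol is the one at C6 of the target, so MeI and K2CO3 in acetone give the methyl ether 5-[(2R,8S)-2,8-bis(TBSO)tridecyl]-7-methoxy-2,2-dimethyl-4H-1,3-benzodioxin-4-one F2 without any question of site selectivity. Bu4NF in THF then removes both silyl groups, and the C3 alkoxide opens the benzodioxinone carbonyl with loss of acetone to close ring B. The fallback comes back to the route at 23.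

Step 9. The basic dianion may take a proton from the α-CH2 of the amide instead of adding to it, which stalls the acylation and opens the way to loss of silanolate. The keto-dioxinone may also condense with itself.
Fallback: this sets out from 11 and replaces acylation by aldol addition and oxidation. i-Bu2AlH in THF at −78 °C reduces the Weinreb amide to the aldehyde (3R,9S)-3,9-bis(TBSO)tetradecanal F3. Dianion 15 should add to F3 at −78 °C through its terminal carbon faster than any proton transfer, to give 6-[(6R,12S)-6,12-bis(TBSO)-4-hydroxy-2-oxoheptadecyl]-2,2-dimethyl-4H-1,3-dioxin-4-one F4 as a mixture of C4 epimers. Oxidation with Dess–Martin periodinane (NaHCO3, CH2Cl2, 0 °C to rt, reagent held close to one equivalent) gives the 1,3-diketone. The fallback comes back to the route at 16.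

Step 4. Hydride delivery may not stop at one ester or at the aldehyde stage, so that diol-derived and doubly reduced material accumulates and the statistical mixture is hard to separate.
Fallback: this sets out from 7 and differentiates the ends by hydrolysis and chemoselective reduction. LiOH (1 equiv) in THF–MeOH–H2O gives the mono-acid (3R,9R)-3,9-bis(TBSO)-11-methoxy-11-oxoundecanoic acid F5, which is separated from unchanged 7 by acid–base extraction; any diacid is re-esterified to 7. BH3·SMe2 in THF at 0 °C reduces the acid and leaves the ester, giving methyl (3R,9R)-3,9-bis(TBSO)-11-hydroxyundecanoate F6. Oxidation with Dess–Martin periodinane gives the aldehyde. The fallback comes back to the route at 8.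

**Further compounds**

F1 | step 10 | 5-[(2R,8S)-2,8-bis(tert-butyldimethylsilyloxy)tridecyl]-7-hydroxy-2,2-dimethyl-4H-1,3-benzodioxin-4-one | CC1(C)OC(=O)c2c(C[C@H](O[Si](C)(C)C(C)(C)C)CCCCC[C@@H](O[Si](C)(C)C(C)(C)C)CCCCC)cc(O)cc2O1
F2 | step 10 | 5-[(2R,8S)-2,8-bis(tert-butyldimethylsilyloxy)tridecyl]-7-methoxy-2,2-dimethyl-4H-1,3-benzodioxin-4-one | CC1(C)OC(=O)c2c(C[C@H](O[Si](C)(C)C(C)(C)C)CCCCC[C@@H](O[Si](C)(C)C(C)(C)C)CCCCC)cc(OC)cc2O1
F3 | step 9 | (3R,9S)-3,9-bis(tert-butyldimethylsilyloxy)tetradecanal | O=CC[C@H](O[Si](C)(C)C(C)(C)C)CCCCC[C@@H](O[Si](C)(C)C(C)(C)C)CCCCC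
F4 | step 9 | 6-[(6R,12S)-6,12-bis(tert-butyldimethylsilyloxy)-4-hydroxy-2-oxoheptadecyl]-2,2-dimethyl-4H-1,3-dioxin-4-one (C4 epimers) | CC1(C)OC(=O)C=C(CC(=O)CC(O)C[C@H](O[Si](C)(C)C(C)(C)C)CCCCC[C@@H](O[Si](C)(C)C(C)(C)C)CCCCC)O1
F5 | step 4 | (3R,9R)-3,9-bis(tert-butyldimethylsilyloxy)-11-methoxy-11-oxoundecanoic acid | COC(=O)C[C@H](O[Si](C)(C)C(C)(C)C)CCCCC[C@@H](O[Si](C)(C)C(C)(C)C)CC(=O)O
F6 | step 4 | methyl (3R,9R)-3,9-bis(tert-butyldimethylsilyloxy)-11-hydroxyundecanoate | COC(=O)C[C@H](O[Si](C)(C)C(C)(C)C)CCCCC[C@@H](O[Si](C)(C)C(C)(C)C)CCO
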